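Ring B is cut across C1–C2 and C5–C6. Its C2(OMe)–C3(prenyl)–C4(OH)–C5(H) edge is the methyl enol ether of symmetric 2-prenylcyclohexane-1,3-dione, while C1 (aroyl) and C6 come from an aryl alkynyl ketone. One Diels–Alder/retro-Diels–Alder (Alder–Rickert) operation joins a 1-methoxy-3-silyloxycyclohexa-1,3-diene to a 3-bromo-1-arylpropynone, expels ethylene and delivers the fully substituted ring B, with bromine marking the C6 oxygen. The ring A phenol is carried as a tert-butyldimethylsilyl ether, so that the closing palladium-catalysed hydroxylation with KOH also unmasks it and no acid meets the ortho-prenyl phenol.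

Key step: step 8

Remark: the target has no stereocentre; alcohol 10 and the bridged adduct 13 are racemic, and their stereocentres are erased in steps 6 and 8.

Step 1
Reactants: 1 cyclohexane-1,3-dione; 2 prenyl bromide (1-bromo-3-methylbut-2-ene)
Product: 3 2-(3-methylbut-2-enyl)cyclohexane-1,3-dione
Conditions: KOH (1 equiv), H2O, 0 °C to rt
Reagents that add atoms: none
Why: SN2 C-alkylation of the ambident potassium enolate of the 1,3-dione, in which water hydrogen-bonds the enolate oxygens and the soft allylic bromide favours attack through C2.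

Step 2
Reactants: 3 2-(3-methylbut-2-enyl)cyclohexane-1,3-dione
Product: 4 3-methoxy-2-(3-methylbut-2-enyl)cyclohex-2-en-1-one
Conditions: Me2SO4, K2CO3, acetone, reflux
Reagents that add atoms: dimethyl sulfate, COS(=O)(=O)OC
Why: O-methylation of the vinylogous carboxylate by a hard electrophile; the dione is symmetric, so either oxygen gives the same enol ether, and the acid-free medium keeps the prenyl group from cyclizing onto the enol oxygen.

Step 3
Reactants: 4 3-methoxy-2-(3-methylbut-2-enyl)cyclohex-2-en-1-one
Product: 6 1-methoxy-2-(3-methylbut-2-enyl)-3-(trimethylsilyloxy)cyclohexa-1,3-diene, via lithium dienolate 5 (not isolated)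
Conditions: LiN(iPr)2 (lithium diisopropylamide, 1.1 equiv), THF, −78 °C; Me3SiCl, −78 °C to rt; pentane, filtration, used crude
Reagents that add atoms: chlorotrimethylsilane, C[Si](C)(C)Cl
Why: Kinetic deprotonation of the vinylogous ester at the α′ methylene (C6) gives the cross-conjugated dienolate, and O-silylation (silyl enol ether formation) locks it as the 1-methoxy-3-silyloxy diene.

Step 4
Reactants: 7 vanillin
Product: 8 4-(tert-butyldimethylsilyloxy)-3-methoxybenzaldehyde
Conditions: TBSCl, imidazole, DMF, rt
Reagents that add atoms: tert-butyldimethylsilyl chloride, CC(C)(C)[Si](C)(C)Cl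
Why: Imidazole-promoted silylation of the phenol gives an aryl silyl ether that should survive the Grignard, oxidation, bromination and thermal steps and still fall to hydroxide in step 9.

Step 5
Reactants: 8 4-(tert-butyldimethylsilyloxy)-3-methoxybenzaldehyde; 9 ethynylmagnesium bromide (HC≡CMgBr)
Product: 10 rac-1-[4-(tert-butyldimethylsilyloxy)-3-methoxyphenyl]prop-2-yn-1-ol
Conditions: THF, 0 °C; sat. aq. NH4Cl
Reagents that add atoms: none
Why: Grignard 1,2-addition of the alkynyl nucleophile to the aldehyde; the carbinol centre forms without control (racemic) and is removed by the oxidation in step 6.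

Step 6
Reactants: 10 rac-1-[4-(tert-butyldimethylsilyloxy)-3-methoxyphenyl]prop-2-yn-1-ol
Product: 11 1-[4-(tert-butyldimethylsilyloxy)-3-methoxyphenyl]prop-2-yn-1-one
Conditions: MnO2 (activated, excess), CH2Cl2, rt
Reagents that add atoms: none
Why: Selective MnO2 oxidation of a doubly activated (benzylic and propargylic) secondary alcohol to the ynone under neutral conditions that leave the silyl ether and the terminal alkyne untouched.

Step 7
Reactants: 11 1-[4-(tert-butyldimethylsilyloxy)-3-methoxyphenyl]prop-2-yn-1-one
Product: 12 3-bromo-1-[4-(tert-butyldimethylsilyloxy)-3-methoxyphenyl]prop-2-yn-1-one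
Conditions: NBS, AgNO3 (10 mol%), acetone, rt, dark
Reagents that add atoms: N-bromosuccinimide, O=C1CCC(=O)N1Br
Why: Silver-catalysed electrophilic bromination of the terminal alkyne (through the silver acetylide, RC≡CAg), a standard route to 1-bromoalkynes that is also used on terminal ynones.

Step 8
Reactants: 6 1-methoxy-2-(3-methylbut-2-enyl)-3-(trimethylsilyloxy)cyclohexa-1,3-diene; 12 3-bromo-1-[4-(tert-butyldimethylsilyloxy)-3-methoxyphenyl]prop-2-yn-1-one
Product: 15 [6-bromo-4-hydroxy-2-methoxy-3-(3-methylbut-2-enyl)phenyl][4-(tert-butyldimethylsilyloxy)-3-methoxyphenyl]methanone, via bicyclooctadiene adduct 13 (not isolated), via aryl trimethylsilyl ether 14 (not isolated)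
Conditions: 6 (1.5 equiv), o-xylene, sealed tube, 110 °C then 150 °C; then citric acid (cat.), MeOH, rt
Reagents that add atoms: none
Why: Diene 6, electron-rich through its C1 methoxy and C3 silyloxy groups, and the electron-poor alkyne of 12 should combine in a concerted, asynchronous normal-demand [4+2] cycloaddition to the bridged adduct 13, which on stronger heating undergoes a retro-[4+2] reaction that expels the saturated two-carbon bridge as ethylene and leaves ring B as the aryl silyl ether 14, methanolysed to the C4 phenol on work-up. The closest known reaction type is the Alder–Rickert arene synthesis from 1,3-dioxygenated cyclohexa-1,3-dienes and acetylenic ketones or esters. Ring B is closed by intermolecular two-bond [4+2] annulation (C1–C2 and C5–C6 formed in the same event, first as part of the bicyclo[2.2.2]octadiene) and is unveiled as a benzene ring by cycloreversion, with aromatization as the driving force. No stereocentre is created in the product; the two bridgehead centres of 13 arise as a racemic pair whose relative configuration is dictated by the bicycle, and both are erased when ethylene leaves. The selectivity needed is regiochemical, and it is secured by matched polarization: the unsubstituted diene terminus (C4 of 6), the site made nucleophilic by both oxygen donors, bonds to the bromine-bearing β-carbon of the ynone while the methoxy-bearing terminus bonds to the acyl-bearing α-carbon, which places the aroyl group at C1 between OMe and Br and the bromine at C6. Chemoselectivity follows from electronics, since the isolated prenyl alkene is no dienophile for an electron-rich diene, and the staged heating lets the bromoynone be consumed before the higher temperature needed for ethylene loss is reached.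

Step 9
Reactants: 15 [6-bromo-4-hydroxy-2-methoxy-3-(3-methylbut-2-enyl)phenyl][4-(tert-butyldimethylsilyloxy)-3-methoxyphenyl]methanone
Product: 17 [4,6-dihydroxy-2-methoxy-3-(3-methylbut-2-enyl)phenyl](4-hydroxy-3-methoxyphenyl)methanone, via desilylated bromide 16 (not isolated)
Conditions: KOH (6 equiv), Pd2(dba)3 (2 mol%), 2-di-tert-butylphosphino-2′,4′,6′-triisopropylbiphenyl (8 mol%), 1,4-dioxane/H2O 1:1, degassed, 100 °C; then 1 M HCl to pH 5, 0 °C
Reagents that add atoms: potassium hydroxide, [K+].[OH-]
Why: Aqueous KOH should first cleave the para-acyl aryl silyl ether by attack at silicon, and the aryl bromide then undergoes the known palladium-catalysed hydroxylation of aryl halides (oxidative addition to zerovalent palladium, bromide–hydroxide exchange, C–O reductive elimination enforced by the bulky di-tert-butylbiarylphosphine), a C–O cross-coupling that tolerates ketones, phenoxides and isolated alkenes.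

Compound list
1 | cyclohexane-1,3-dione | O=C1CCCC(=O)C1 | starting material
2 | prenyl bromide (1-bromo-3-methylbut-2-ene) | CC(C)=CCBr | starting material
3 | 2-(3-methylbut-2-enyl)cyclohexane-1,3-dione | CC(C)=CCC1C(=O)CCCC1=O | intermediate
4 | 3-methoxy-2-(3-methylbut-2-enyl)cyclohex-2-en-1-one | COC1=C(CC=C(C)C)C(=O)CCC1 | intermediate
5 | lithium 5-methoxy-6-(3-methylbut-2-enyl)cyclohexa-1,5-dien-1-olate (kinetic dienolate of 4) | [Li+].COC1=C(CC=C(C)C)C([O-])=CCC1 | intermediate
6 | 1-methoxy-2-(3-methylbut-2-enyl)-3-(trimethylsilyloxy)cyclohexa-1,3-diene | COC1=C(CC=C(C)C)C(O[Si](C)(C)C)=CCC1 | intermediate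
7 | vanillin | COc1cc(C=O)ccc1O | starting material
8 | 4-(tert-butyldimethylsilyloxy)-3-methoxybenzaldehyde | COc1cc(C=O)ccc1O[Si](C)(C)C(C)(C)C | intermediate
9 | ethynylmagnesium bromide | C#C[Mg]Br | starting material
10 | rac-1-[4-(tert-butyldimethylsilyloxy)-3-methoxyphenyl]prop-2-yn-1-ol (racemic) | COc1cc(C(O)C#C)ccc1O[Si](C)(C)C(C)(C)C | intermediate
11 | 1-[4-(tert-butyldimethylsilyloxy)-3-methoxyphenyl]prop-2-yn-1-one | COc1cc(C(=O)C#C)ccc1O[Si](C)(C)C(C)(C)C | intermediate
12 | 3-bromo-1-[4-(tert-butyldimethylsilyloxy)-3-methoxyphenyl]prop-2-yn-1-one | COc1cc(C(=O)C#CBr)ccc1O[Si](C)(C)C(C)(C)C | intermediate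
13 | [3-bromo-1-methoxy-6-(3-methylbut-2-enyl)-5-(trimethylsilyloxy)bicyclo[2.2.2]octa-2,5-dien-2-yl][4-(tert-butyldimethylsilyloxy)-3-methoxyphenyl]methanone (racemic; bridgehead configuration fixed by the bicycle) | COC12CCC(C(Br)=C1C(=O)c1ccc(O[Si](C)(C)C(C)(C)C)c(OC)c1)C(O[Si](C)(C)C)=C2CC=C(C)C | intermediate
14 | [6-bromo-2-methoxy-3-(3-methylbut-2-enyl)-4-(trimethylsilyloxy)phenyl][4-(tert-butyldimethylsilyloxy)-3-methoxyphenyl]methanone | COc1cc(C(=O)c2c(Br)cc(O[Si](C)(C)C)c(CC=C(C)C)c2OC)ccc1O[Si](C)(C)C(C)(C)C | intermediate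
15 | [6-bromo-4-hydroxy-2-methoxy-3-(3-methylbut-2-enyl)phenyl][4-(tert-butyldimethylsilyloxy)-3-methoxyphenyl]methanone | COc1cc(C(=O)c2c(Br)cc(O)c(CC=C(C)C)c2OC)ccc1O[Si](C)(C)C(C)(C)C | intermediate
16 | [6-bromo-4-hydroxy-2-methoxy-3-(3-methylbut-2-enyl)phenyl](4-hydroxy-3-methoxyphenyl)methanone | COc1cc(C(=O)c2c(Br)cc(O)c(CC=C(C)C)c2OC)ccc1O | intermediate
17 | [4,6-dihydroxy-2-methoxy-3-(3-methylbut-2-enyl)phenyl](4-hydroxy-3-methoxyphenyl)methanone | COc1cc(C(=O)c2c(O)cc(O)c(CC=C(C)C)c2OC)ccc1O | target

Total step count: 9
Longest linear sequence: 6 steps (7 → 8 → 10 → 11 → 12 → 15 → 17; steps 4 to 9)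

Steps most likely to fail

Step 8. The electron-rich silyl dienol ether may attack the brominated alkyne carbon in an ionic sense (bromine transfer to the diene, or addition followed by loss of bromide) faster than the concerted cycloaddition, and slow ethylene loss may expose the bridged adduct to decomposition. The fallback changes the C6 marker to chlorine, whose stronger and less polarizable bond to the alkyne carbon is not prone to halogen transfer. It sets out from 10 and 6 and comes back to the route at 17. Alcohol 10 would be doubly deprotonated with n-BuLi (2 equiv, THF, −78 °C) and the acetylide chlorinated with N-chlorosuccinimide to give rac-3-chloro-1-[4-(tert-butyldimethylsilyloxy)-3-methoxyphenyl]prop-2-yn-1-ol F1. MnO2 oxidation would give 3-chloro-1-[4-(tert-butyldimethylsilyloxy)-3-methoxyphenyl]prop-2-yn-1-one F2. Heating F2 with diene 6 as in step 8 should lead through the chloro bicyclooctadiene adduct F3 and the chloro aryl trimethylsilyl ether F4 to [6-chloro-4-hydroxy-2-methoxy-3-(3-methylbut-2-enyl)phenyl][4-(tert-butyldimethylsilyloxy)-3-methoxyphenyl]methanone F5 after methanolysis. The conditions of step 9, whose catalyst also activates aryl chlorides, would then lead through the desilylated chloride [6-chloro-4-hydroxy-2-methoxy-3-(3-methylbut-2-enyl)phenyl](4-hydroxy-3-methoxyphenyl)methanone F6 to the target 17.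

Step 9. The phenoxides present may couple with the arylpalladium intermediate to give diaryl ethers, the ortho-acyl phenoxide product may bind and slow the catalyst, or the bromide may be reduced instead of hydroxylated. The fallback replaces C–O coupling by borylation and oxidation. It sets out from 15 and comes back at 17. Miyaura borylation of 15 (bis(pinacolato)diboron, PdCl2(dppf), KOAc, 1,4-dioxane, 85 °C) would give [4-hydroxy-2-methoxy-3-(3-methylbut-2-enyl)-6-(4,4,5,5-tetramethyl-1,3,2-dioxaborolan-2-yl)phenyl][4-(tert-butyldimethylsilyloxy)-3-methoxyphenyl]methanone F7. Oxidation of the carbon–boron bond with NaBO3·4H2O in THF/water at rt, which leaves the prenyl alkene alone, would give [4,6-dihydroxy-2-methoxy-3-(3-methylbut-2-enyl)phenyl][4-(tert-butyldimethylsilyloxy)-3-methoxyphenyl]methanone F8. K2CO3 in methanol at rt would then remove the silyl ether to give 17.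

Step 1. O-alkylation and double C-alkylation of the ambident enolate may compete with mono C-prenylation. The fallback replaces the SN2 alkylation by a Tsuji–Trost allylic alkylation. It sets out from 1 and comes back at 3. Treating 1 with prenyl acetate, Pd(PPh3)4 (cat.) and Et3N in THF at 60 °C should give 3, because O-allylated material is re-ionized by zerovalent palladium and funnelled to the C-alkylated dione, and the stabilized nucleophile attacks the less substituted terminus of the 1,1-dimethylallyl palladium intermediate.

Further compounds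
F1 | step 8 | rac-3-chloro-1-[4-(tert-butyldimethylsilyloxy)-3-methoxyphenyl]prop-2-yn-1-ol (racemic) | COc1cc(C(O)C#CCl)ccc1O[Si](C)(C)C(C)(C)C
F2 | step 8 | 3-chloro-1-[4-(tert-butyldimethylsilyloxy)-3-methoxyphenyl]prop-2-yn-1-one | COc1cc(C(=O)C#CCl)ccc1O[Si](C)(C)C(C)(C)C
F3 | step 8 | [3-chloro-1-methoxy-6-(3-methylbut-2-enyl)-5-(trimethylsilyloxy)bicyclo[2.2.2]octa-2,5-dien-2-yl][4-(tert-butyldimethylsilyloxy)-3-methoxyphenyl]methanone (racemic) | COC12CCC(C(Cl)=C1C(=O)c1ccc(O[Si](C)(C)C(C)(C)C)c(OC)c1)C(O[Si](C)(C)C)=C2CC=C(C)C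
F4 | step 8 | [6-chloro-2-methoxy-3-(3-methylbut-2-enyl)-4-(trimethylsilyloxy)phenyl][4-(tert-butyldimethylsilyloxy)-3-methoxyphenyl]methanone | COc1cc(C(=O)c2c(Cl)cc(O[Si](C)(C)C)c(CC=C(C)C)c2OC)ccc1O[Si](C)(C)C(C)(C)C
F5 | step 8 | [6-chloro-4-hydroxy-2-methoxy-3-(3-methylbut-2-enyl)phenyl][4-(tert-butyldimethylsilyloxy)-3-methoxyphenyl]methanone | COc1cc(C(=O)c2c(Cl)cc(O)c(CC=C(C)C)c2OC)ccc1O[Si](C)(C)C(C)(C)C
F6 | step 8 | [6-chloro-4-hydroxy-2-methoxy-3-(3-methylbut-2-enyl)phenyl](4-hydroxy-3-methoxyphenyl)methanone | COc1cc(C(=O)c2c(Cl)cc(O)c(CC=C(C)C)c2OC)ccc1O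
F7 | step 9 | [4-hydroxy-2-methoxy-3-(3-methylbut-2-enyl)-6-(4,4,5,5-tetramethyl-1,3,2-dioxaborolan-2-yl)phenyl][4-(tert-butyldimethylsilyloxy)-3-methoxyphenyl]methanone | COc1cc(C(=O)c2c(B3OC(C)(C)C(C)(C)O3)cc(O)c(CC=C(C)C)c2OC)ccc1O[Si](C)(C)C(C)(C)C
F8 | step 9 | [4,6-dihydroxy-2-methoxy-3-(3-methylbut-2-enyl)phenyl][4-(tert-butyldimethylsilyloxy)-3-methoxyphenyl]methanone | COc1cc(C(=O)c2c(O)cc(O)c(CC=C(C)C)c2OC)ccc1O[Si](C)(C)C(C)(C)C
F0 | step 1 | none | none
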